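**Plan**
1. Retrosynthesis: the O1–C2 bond is cut, and with it its twin O1–C5 through the C2 axis, so that O1 is exchanged for a zirconocene. The C3–C4 bond of the resulting trans-3,4-disubstituted zirconacyclopentane is cut next. This leaves two molecules of 4-allyl-1,2-dimethoxybenzene, so the target is 2 × C11H14O2 plus one O atom.
2. Enabling feature: O1 lies on the C2 axis between two homotopic CH2 groups (C2, C5). Each is attached to a CH (C3, C4) that bears an arylmethyl group whose arene is insulated by one CH2. Two 1-alkenes coupled head to head at divalent zirconium give a five-membered metallacycle with exactly this pattern.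
3. Forward order: steps 1 and 2 supply the enantiopure ansa-zirconocene template. Step 3 joins C3–C4 in a temporary Zr ring, turns one Zr–C bond into C–Br and the other into C–O, and closes the tetrahydrofuran ring by O–CH2 bond formation, which also removes the template.
4. Stereochemistry: trans comes from equilibration of the metallacycle and (3R,4R) from the C2-symmetric (S,S) ligand. Both centres arise in step 3 and lie β to every bond changed afterwards.

Key step: step 3

Abbreviation: EBTHI = ethane-1,2-diylbis(η5-4,5,6,7-tetrahydroinden-1-yl), C20H24, a dianionic bridged bis(cyclopentadienyl)-type ligand.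

Assumption: the planar chirality of the metallocene and the axial chirality of binaphthol cannot be written in SMILES, and the former is carried by the names; the pairing of (S,S) ligand and (3R,4R) ring rests on the quadrant model given in step 3, and the (R,R)-dichloride left over in step 1 would serve if the sense proved opposite.

**Step 1**
Reactants: 1 rac-(EBTHI)ZrCl2; 2 1,1'-bi-2-naphthol (the enantiomer that delivers 3)
Product: 3 (S,S)-(EBTHI)Zr[1,1'-bi-2-naphtholate]
Conditions: 2 (0.5 equiv), Et3N (1.1 equiv), toluene, 80 °C; filter; crystallise from toluene/hexane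
Reagents that add atoms: none
Why: Resolution by diastereomeric derivatisation (chloride/aryloxide exchange at tetravalent zirconium): the chosen enantiomer of the C2-symmetric binaphtholate can chelate across the wedge only of the matching (S,S)-metallocene, so half an equivalent picks out this enantiomer and leaves the (R,R)-dichloride unchanged; no carbon stereocentre is formed.

**Step 2**
Reactants: 3 (S,S)-(EBTHI)Zr[1,1'-bi-2-naphtholate]
Product: 4 (S,S)-(EBTHI)ZrCl2
Conditions: HCl (2 M in Et2O, 2.0 equiv), toluene/Et2O, 0 °C; filter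
Reagents that add atoms: hydrogen chloride, Cl
Why: Protonolysis of the two Zr–O(aryl) bonds by anhydrous HCl is the standard return of a metallocene aryloxide to its dichloride; it leaves the η5-bound ligand and its planar chirality untouched and lets the poorly soluble dichloride separate from free binaphthol.

**Step 3**
Reactants: 4 (S,S)-(EBTHI)ZrCl2; 5 4-allyl-1,2-dimethoxybenzene (methyl eugenol, 2 equiv)
Product: 12 (3R,4R)-3,4-bis(3,4-dimethoxybenzyl)tetrahydrofuran, via dibutylzirconocene 6 (not isolated), via butene complex 7 (not isolated), via zirconacyclopentane 8 (not isolated), via bromoalkylzirconocene imidate 9 (not isolated), via zirconium alkoxide 10 (not isolated), via bromohydrin 11 (not isolated)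
Conditions: n-BuLi (2.0 equiv), THF, −78 °C; 5 (2.0 equiv), −78 to 23 °C, Ar sweep; NBS (1.0 equiv), −78 °C; anhydrous t-BuOOH in decane (1.0 equiv), −78 to 0 °C; 2 M aq NaOH, 23 to 40 °C
Reagents that add atoms: tert-butyl hydroperoxide, CC(C)(C)OO
Why: Proposed new method: loss of butane from 6 gives the divalent zirconium complex 7, its butene is displaced by 5, and two bound alkenes couple oxidatively at their internal carbons to close the temporary five-membered ring of 8 (C3–C4 bond), the closest known reactions being the reversible head-to-head pairing of 1-alkenes on zirconocene and the enantioselective cyclisation of tethered 1,6-dienes through trans-fused zirconabicycles on this same ligand; new are the untethered enantioselective pairing and the exchange of Zr for O that follows. Regiochemistry follows from the CH2 spacer, which makes each arylmethyl group behave as an alkyl group and take a β position away from the ligand, and the trans relation at C3/C4 follows from equilibration to the pseudo-diequatorial ring. The absolute configuration is set by the ligand: seen from the open side, the six-membered rings of the (S,S) ligand fill the upper right and lower left quadrants, so the ring that points its arylmethyl groups to the upper left and lower right, which is (3R,4R), should be the stable one, and since the (3S,4S) ring needs the wrong face of both alkenes a moderate bias per alkene is squared while a single error ends in the separable cis (meso) series. NBS then cleaves one Zr–C bond with transfer of Br to carbon (known electrophilic halogenolysis of alkylzirconocenes); the two bonds are homotopic through the C2 axis, so either gives 9, and a second cleavage is slower because the acyclic alkyl(imidato) complex is less strained and less electron-rich than the dialkyl metallacycle, while the low temperature keeps NBS off the dimethoxyarenes. t-BuOOH protonates off the imidate, binds as peroxide, and the remaining alkyl group shifts from Zr to the bound oxygen with O–O cleavage (known for alkylzirconocene halides and alkyl(tert-butylperoxo)metallocenes), so that in 10 one former Zr–C carbon is an electrophile and the other carries the nucleophilic oxygen. Aqueous NaOH frees 11 from zirconium and its alkoxide displaces bromide in a 5-exo-tet SN2 (Williamson) closure that forms the O–CH2 bond of the tetrahydrofuran at a non-stereogenic carbon, so C3 and C4 are carried over unchanged.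

**Compound list**
1 | rac-(EBTHI)ZrCl2 | Cl[Zr+2]Cl.C(C[c-]1ccc2CCCCc12)[c-]1ccc2CCCCc12 | starting material
2 | 1,1'-bi-2-naphthol (one enantiomer) | Oc1ccc2ccccc2c1-c1c(O)ccc2ccccc12 | starting material
3 | (S,S)-(EBTHI)Zr[1,1'-bi-2-naphtholate] | O1c2ccc3ccccc3c2-c2c(O[Zr+2]1)ccc1ccccc21.C(C[c-]1ccc2CCCCc12)[c-]1ccc2CCCCc12 | intermediate
4 | (S,S)-(EBTHI)ZrCl2 | Cl[Zr+2]Cl.C(C[c-]1ccc2CCCCc12)[c-]1ccc2CCCCc12 | intermediate
5 | 4-allyl-1,2-dimethoxybenzene (methyl eugenol) | C=CCc1ccc(OC)c(OC)c1 | starting material
6 | (S,S)-(EBTHI)Zr(n-Bu)2 | CCCC[Zr+2]CCCC.C(C[c-]1ccc2CCCCc12)[c-]1ccc2CCCCc12 | intermediate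
7 | (S,S)-(EBTHI)Zr(η2-1-butene), drawn as the metallacyclopropane | CCC1C[Zr+2]1.C(C[c-]1ccc2CCCCc12)[c-]1ccc2CCCCc12 | intermediate
8 | (S,S)-(EBTHI)Zr[(3R,4R)-3,4-bis(3,4-dimethoxybenzyl)butane-1,4-diyl], the zirconacyclopentane | COc1ccc(C[C@H]2C[Zr+2]C[C@@H]2Cc2ccc(OC)c(OC)c2)cc1OC.C(C[c-]1ccc2CCCCc12)[c-]1ccc2CCCCc12 | intermediate
9 | (S,S)-(EBTHI)Zr[(2R,3R)-4-bromo-2,3-bis(3,4-dimethoxybenzyl)butyl](succinimidate) | COc1ccc(C[C@@H](CBr)[C@H](C[Zr+2]N2C(=O)CCC2=O)Cc2ccc(OC)c(OC)c2)cc1OC.C(C[c-]1ccc2CCCCc12)[c-]1ccc2CCCCc12 | intermediate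
10 | (S,S)-(EBTHI)Zr[(2R,3R)-4-bromo-2,3-bis(3,4-dimethoxybenzyl)butoxide](O-t-Bu) | COc1ccc(C[C@@H](CBr)[C@H](CO[Zr+2]OC(C)(C)C)Cc2ccc(OC)c(OC)c2)cc1OC.C(C[c-]1ccc2CCCCc12)[c-]1ccc2CCCCc12 | intermediate
11 | (2R,3R)-4-bromo-2,3-bis(3,4-dimethoxybenzyl)butan-1-ol | COc1ccc(C[C@@H](CBr)[C@H](CO)Cc2ccc(OC)c(OC)c2)cc1OC | intermediate
12 | (3R,4R)-3,4-bis(3,4-dimethoxybenzyl)tetrahydrofuran | COc1ccc(C[C@H]2COC[C@@H]2Cc2ccc(OC)c(OC)c2)cc1OC | target

**Step count**
Total step count: 3.
Longest linear sequence: 3 steps (1 to 3 to 4 to 12). The carbon skeleton and the ring of 12 are made from 5 in one step.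

**Steps most likely to fail**

Step 3. Several processes may go wrong:
- facial selection by the ligand may be weak in the untethered alkene pairing
- the allyl double bond may migrate into conjugation with the arene on divalent zirconium
- both Zr–C bonds may be brominated
- the hydroperoxide may protonate the Zr–C bond instead of oxidising it

The fallback uses auxiliary-controlled oxidative enolate homocoupling, all of it known chemistry. It sets out from 5 and comes back at 12.
- Hydroboration–oxidation of 5 (9-BBN, THF; NaOH, H2O2) should give 3-(3,4-dimethoxyphenyl)propan-1-ol F1.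
- Oxidation of F1 (TEMPO cat., PhI(OAc)2, MeCN/H2O) should give 3-(3,4-dimethoxyphenyl)propanoic acid F2.
- N-acylation of (S)-4-isopropyloxazolidin-2-one with F2 (pivaloyl chloride, Et3N, LiCl, THF) should give (S)-3-[3-(3,4-dimethoxyphenyl)propanoyl]-4-isopropyloxazolidin-2-one F3.
- Enolisation (LiN(i-Pr)2, THF, −78 °C) and oxidation with TiCl4 should join two enolates, each on the face away from its isopropyl group. This should give (2R,3R)-2,3-bis(3,4-dimethoxybenzyl)-1,4-bis[(S)-4-isopropyl-2-oxooxazolidin-3-yl]butane-1,4-dione F4.
- Reduction with LiBH4 and MeOH in THF should give (2R,3R)-2,3-bis(3,4-dimethoxybenzyl)butane-1,4-diol F5.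
- TsCl in pyridine should form (2R,3R)-2,3-bis(3,4-dimethoxybenzyl)-4-hydroxybutyl 4-methylbenzenesulfonate F6, which should close in the flask to 12.

Step 1. Discrimination between the two metallocene enantiomers may be incomplete during the aryloxide exchange, or unreacted dichloride may co-crystallise with the product. The fallback sets out from 1 and comes back at 4.
- Both enantiomers are derivatised completely with (R)-O-acetylmandelic acid (2 equiv, Et3N, toluene).
- The two diastereomeric biscarboxylates are then parted by fractional crystallisation.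
- (S,S)-(EBTHI)Zr[(R)-O-acetylmandelate]2 F7 is kept and (R,R)-(EBTHI)Zr[(R)-O-acetylmandelate]2 F8 is set aside.
- HCl in Et2O should convert F7 into 4.

Step 2. A local excess of acid may attack the Zr–ring bonds, or the chelating aryloxide may be cleaved only in part. The fallback sets out from 3 and comes back at 4.
- MeLi (2 equiv, Et2O) displaces the binaphtholate as its dilithium salt, which is filtered off.
- This should give the hexane-soluble (S,S)-(EBTHI)ZrMe2 F9.
- Two equivalents of HCl in Et2O should turn F9 into 4 by clean Zr–CH3 protonolysis.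

**Further compounds**
F1 | step 3 | 3-(3,4-dimethoxyphenyl)propan-1-ol | COc1ccc(CCCO)cc1OC
F2 | step 3 | 3-(3,4-dimethoxyphenyl)propanoic acid | COc1ccc(CCC(=O)O)cc1OC
F3 | step 3 | (S)-3-[3-(3,4-dimethoxyphenyl)propanoyl]-4-isopropyloxazolidin-2-one | COc1ccc(CCC(=O)N2C(=O)OC[C@@H]2C(C)C)cc1OC
F4 | step 3 | (2R,3R)-2,3-bis(3,4-dimethoxybenzyl)-1,4-bis[(S)-4-isopropyl-2-oxooxazolidin-3-yl]butane-1,4-dione | COc1ccc(C[C@@H](C(=O)N2C(=O)OC[C@@H]2C(C)C)[C@H](C(=O)N2C(=O)OC[C@@H]2C(C)C)Cc2ccc(OC)c(OC)c2)cc1OC
F5 | step 3 | (2R,3R)-2,3-bis(3,4-dimethoxybenzyl)butane-1,4-diol | COc1ccc(C[C@@H](CO)[C@H](CO)Cc2ccc(OC)c(OC)c2)cc1OC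
F6 | step 3 | (2R,3R)-2,3-bis(3,4-dimethoxybenzyl)-4-hydroxybutyl 4-methylbenzenesulfonate | COc1ccc(C[C@@H](COS(=O)(=O)c2ccc(C)cc2)[C@H](CO)Cc2ccc(OC)c(OC)c2)cc1OC
F7 | step 1 | (S,S)-(EBTHI)Zr[(R)-O-acetylmandelate]2 | CC(=O)O[C@@H](C(=O)[O-])c1ccccc1.CC(=O)O[C@@H](C(=O)[O-])c1ccccc1.[Zr+4].C(C[c-]1ccc2CCCCc12)[c-]1ccc2CCCCc12
F8 | step 1 | (R,R)-(EBTHI)Zr[(R)-O-acetylmandelate]2 | CC(=O)O[C@@H](C(=O)[O-])c1ccccc1.CC(=O)O[C@@H](C(=O)[O-])c1ccccc1.[Zr+4].C(C[c-]1ccc2CCCCc12)[c-]1ccc2CCCCc12
F9 | step 2 | (S,S)-(EBTHI)ZrMe2 | C[Zr+2]C.C(C[c-]1ccc2CCCCc12)[c-]1ccc2CCCCc12
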